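36.6% of the substrate charged was where larch levelled off, on average over its last readings, although larch held 4.00 cedar charges of second catalyst. Cedar, which was colder, had reached 45% at its last reading and was still creeping up. I am leaving you these flasks:

| flask | substrate | reagent | free catalyst | second catalyst | temperature | remark | time |
|---|---|---|---|---|---|---|---|
| cedar | 0.30 M | 0.30 M | 19 mM | 2.1 mM | 0 °C | run made earlier |  |
| larch | 0.30 M | 0.30 M | 19 mM | 8.4 mM | 33 °C | run made earlier |  |
| violet | 0.30 M | 0.300 M | 19 mM | 4.2 mM | 45 °C |  | 6.0 min |
| amber | 0.30 M | 0.300 M | 19 mM | 4.2 mM | −15 °C |  | 6.0 min |
| red | 0.30 M | 0.300 M | 19 mM | 4.2 mM | 25 °C |  | 6.0 min |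
| blue | 0.30 M | 0.300 M | 19 mM | 4.2 mM | 5 °C |  | 6.0 min |

- cedar (time / min: target / %): 12.0: 16; 25.0: 25; 40.0: 37; 50.0: 40; 60.0: 41; 80.0: 45
- larch (time / min: target / %): 0.833: 27; 2.00: 38; 2.50: 35; 5.00: 38; 8.00: 37; 15.0: 35

(each reading ± 2 percentage points)

- steps that have been proposed: second catalyst + open intermediate <-> catalyst intermediate; substrate + free catalyst <-> free catalyst + open intermediate; reagent + catalyst intermediate -> second catalyst + target; reagent -> decomposition product; open intermediate -> side product

* the flask that comes out highest in amount of target, in percent of the substrate charged, or "all alike" when all lie within 1.5 percentage points (violet / amber / red / blue / all alike)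
* target at the end, in percent of the substrate charged, violet
* target at the end, in percent of the substrate charged, amber
* target at the end, in percent of the substrate charged, red
* target at the end, in percent of the substrate charged, blue

In the proposed steps, open intermediate can run back to substrate, but it ends either as target, by way of second catalyst, or as side product. So I carried a selectivity factor, which I called the capture odds: target made per side product made, for each cedar charge of second catalyst in the flask. Counting the rest of the substrate as side product, these odds read 0.818 at cedar's temperature and 0.144 at larch's. I took their logarithm as straight in temperature and gave each flask twice the cedar charge. My estimate of the ceiling, the target of a flask left to finish, is then odds over one plus odds. Red came to odds of 0.440 and a ceiling of 30.5%. Violet came to 13.3%.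

When you arrive, expect red and violet to have finished, with side product holding most of the substrate. Blue and amber have higher estimated ceilings, and I expect them still climbing: cedar, the nearest run in temperature, read 16% at 12.0 min. Don't warm them if you mean to leave them long: my odds per charge read lower at larch's temperature than at cedar's.

The forecast gave violet 18%, amber 6%, red 31% and blue 22%: “Red comes out highest.” Its violet stands above my estimate.

The flasks gave violet 15.5%, amber 4.91%, red 30.3% and blue 20.0%, so red led, as forecast, and violet came out above my estimate.

    second catalyst + open intermediate ⇌ catalyst intermediate (K = 1160 /M, k = 5.54 /M/s, Ea = 50.0 kJ/mol, ΔH = −23.0 kJ/mol)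
    substrate + free catalyst ⇌ free catalyst + open intermediate (K = 1.40, k = 12.0 /M/s, Ea = 38.0 kJ/mol, ΔH = −1.00 kJ/mol)
    reagent + catalyst intermediate → second catalyst + target (k = 0.655 /M/s, Ea = 41.0 kJ/mol)
    reagent → decomposition product (k = 3.94 × 10⁻⁵ /s, Ea = 97.0 kJ/mol)
    open intermediate → side product (k = 0.0170 /s, Ea = 84.0 kJ/mol)
    (constants at 25 °C)

Red led on the clock. With 0.0825% of its substrate left at 6.00 min, red stood at its ceiling and still held 30.4% at 60.0 min. For blue the capture odds give 1.26, an estimated ceiling of 55.8%, and blue left until 60.0 min held 54.3%, ahead of red at that time. The same lengthening took amber from 4.91% to 41.7%.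

All runs stem from a simulated flask on assumed constants, noise included.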